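Z decays to J with a half-life of 3.6 h, in a run of 50 h, so in this flask L.Z has to be made early and then has to last.

    E ⇌ L, rate k1*(cs1 - [L]) while solid is left; crystals form when [L] > cs1 (cs1 = 13 mM, k1 = 0.00103 min⁻¹)
    L + Z → L.Z (k2 = 0.132 M⁻¹ min⁻¹)
    L + L.Z → L.L.Z (k3 = 0.0136 M⁻¹ min⁻¹)
    Q ⇌ L.Z, rate k4*(cs4 - [L.Z]) while solid is left; crystals form when [L.Z] > cs4 (cs4 = 14 mM, k4 = 0.0163 min⁻¹)
    Z → J (k5 = 0.00319 min⁻¹)

E 0.020 M; Z 0.0300 M; time 50 h

- the L.Z and Q together standing at 50 h, as a percentage of the E charged
- the change that raises the amount of L.Z and Q together at 50 h, in percent of the E charged most ("none" if none brings more than 2 percentage points) (red / violet / grey / amber / none)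
- amount of L.Z and Q together at 50 h, in percent of the E charged, after red

- red: doubling the dissolution coefficient of step 4, all else as stated
- violet: doubling the solubility in step 4, all else as stated
- grey: doubling the amount of Z, all else as stated
- amber: doubling the solubility in step 1, all else as stated

- in percentages every species weighs as the E in it: one L.L.Z counts as two
- for L.Z the Q are counted in
- as a solid, counted per litre of solution: E, Q
- at the start none of E is in solution
- run time (flask): 50 h

I draw the curve of L.Z in fractions of the charge. It starts flat, since no L is in solution. L then arrives at 0.0402 h⁻¹ of the charge and climbs towards saturation with a time constant of 16.2 h, so L.Z first grows with the square of time. The knee comes as Z fades, on its time constant of 5.22 h.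

Joining the two ends, I integrate capture over the life of Z and get the window yield W, 19.7 %. In words, it is the capture rate of L by fresh Z, times the saturation as a fraction of the charge, times the dissolution coefficient, divided by the product of the decay constant of Z and the sum of that constant and the dissolution coefficient. I treat it as a ceiling, because fresh Z takes L at 0.00396 min⁻¹, faster than L relaxes, so L lags the climb I assumed.

After the knee, L eats L.Z in a pseudo-first-order loss, with a half-life of 65.3 h at saturation. Letting L lag by one time constant, I reckon that 69.9 % survives, so I commit to 13.8 %. W lies below the saturation of L.Z, 70.0 %, so I expect no Q, and red and violet change nothing. Grey and amber each double W, but amber also speeds the loss, so I choose grey.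

The forecast says 9 %, grey and 9 %, lower than my figure, on the ground that “slow dissolution holds L at only a few mM”.

The flask gives 9.37 %, and 9.37 % after red; the best change is grey, worth 6.9 percentage points against 4.4 points for amber. The ceiling on dissolved L.Z makes no difference.

At 3.23 h, Z goes to J 13 times as fast as it goes to L.Z. The L.Z made in this flask, standing plus the 3.43 % turned over into L.L.Z, comes to 12.8 %, which is 65.0 % of W. In the neighbour flask with 0.012 M of E, W is 32.8 %, and the share of W standing in the first flask gives 15.6 %; L.Z and Q together stand in that neighbour at 16.2 %.

All constants stand for no real mixture; no experiment stands behind them.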